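Q is what the flasks are run for. Its percent of the E charged is read beside E, and in Monday's run at 25.0 h the reading is 74.7 % Q and 23.2 % E.

| setting | Monday's | Wednesday's | Friday's | alder | larch | cedar | elm | birch |
|---|---|---|---|---|---|---|---|---|
| E | 0.015 M | 0.051 M | 0.19 M | 0.20 M | 0.10 M | 0.012 M | 0.050 M | 0.025 M |
| D | 24 mM (held) | 24 mM (held) | 24 mM (held) | 24 mM (held) | 24 mM (held) | 24 mM (held) | 24 mM (held) | 24 mM (held) |
| remark | run made earlier | run made earlier | run made earlier |  |  |  |  |  |
| time |  |  |  | 25 h | 25 h | 25 h | 25 h | 25 h |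

| run | time / h | Q / % | E / % |
|---|---|---|---|
| Monday's | 5.00 | 25.9 | 71.9 |
| Monday's | 10.0 | 48.2 | 54.4 |
| Monday's | 15.0 | 60.9 | 39.6 |
| Monday's | 20.0 | 67.8 | 31.5 |
| Monday's | 25.0 | 74.7 | 23.2 |
| Wednesday's | 2.00 | 10.6 | 88.9 |
| Wednesday's | 4.00 | 22.7 | 79.1 |
| Wednesday's | 8.00 | 38.3 | 62.7 |
| Wednesday's | 12.0 | 48.7 | 50.8 |
| Wednesday's | 25.0 | 64.3 | 33.6 |
| Friday's | 2.00 | 9.2 | 90.4 |
| Friday's | 4.00 | 20.4 | 81.6 |
| Friday's | 8.00 | 32.4 | 66.8 |
| Friday's | 12.0 | 38.9 | 59.6 |
| Friday's | 25.0 | 47.0 | 52.1 |

(scatter of a reading: 1 percentage point)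

- at the start none of X is dissolved
- what may be going on: X -> L; G -> Z; E + X <-> Q + G; D <-> X

- all flasks from highest to lowest amount of Q, in percent of the E charged, at 25 h (alder / larch / cedar / elm / birch)
- the amount of Q, in percent of the E charged of the flask you put first, at 25 h
- the amount of Q, in percent of the E charged of the flask you put last, at 25 h

X starts at nothing, but D is held at 24 mM, and Wednesday's run has already lost 11.1 % of its E by 2.00 h, so X appears within the first readings. At 4.00 h, Wednesday's and Friday's hold 79.1 % and 81.6 % of E, although their charges differ by a factor of 3.73. So early E behaves as pseudo-first-order, and one number can be carried: the time for E to fall to half of its charge at that early pace, the half-life. Monday's 54.4 % at 10.0 h reads as 11.4 h.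

In 25 h that counts as 2.19 half-lives, and as Q of 78.2 % with no way back. But the runs stand lower at 25.0 h, at 74.7 %, 64.3 % and 47.0 %, falling as the charge rises, as a way back through Q + G suggests. So my reckoning ranks the flasks by charge. Alder, charged above Friday's, is put just under Friday's reading of 47.0 %. Cedar, charged below Monday's, is put between 74.7 % and the 78.2 %, near 76.4 %.

The forecast reads cedar > birch > elm > larch > alder, with 75.5 % and 46.3 %: “Lower loading therefore gives a higher percentage of Q.”

The simulation gives cedar > birch > elm > larch > alder, with 76.3 % in cedar and 46.5 % in alder.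

    X → L (k = 0.537 h⁻¹)
    G → Z (k = 0.0170 h⁻¹)
    E + X ⇌ Q + G (K = 3.00, k = 3.11 M⁻¹ h⁻¹)
    D ⇌ X, rate k4*(csat - [X]) (kL = 4.83 h⁻¹)

In alder at 25.0 h, [X] stands at 0.0215 M beside the 24 mM of D. Counted for alder read at 6.0 h, 11.4 h makes 0.526 half-lives and leaves 69.4 % of E, and that flask holds 72.8 %.

The readings come from a simulation with constants of no real substance; noise was put on by code.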